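**Plan**
- Retrosynthetic cuts, in order: O1–C2 of the flavanone ring C; the ring A aryl–C4 bond; the C3–CH2 bond (this CH2 is the future C2); the pyranone ring of the flavone; the acetic acid side chain, traced back to an allyl group.
- Forward: the flavone is built first and its allyl group is shortened to an arylacetic acid. The acid is benzylated on a chiral imide, ring A is attached as an aryl ketone, ring C of the flavanone closes last, and hydrogenolysis ends the route.
- Enabling feature: C2 is benzylic to ring B and para to its 4'-OH. As a CH2 group it can be oxidised to a para-quinone methide that lies next to the ortho hydroxyl of ring A, the future O1.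
- Stereochemistry: C3 comes from an (S)-4-benzyloxazolidinone-directed alkylation (descriptor S in the open chain, R after ring closure, same spatial arrangement). C2 (S) is set trans to C3 in the ring closure.

Key step: step 19

Remark: 3-allyl-4-hydroxybenzaldehyde, 1,3,5-tris(benzyloxy)benzene and (for one fallback) 3,5-bis(benzyloxy)phenol are taken as purchasable.
Abbreviations: FlBn = 2-(benzyloxy)-5-[5-(benzyloxy)-7-methoxy-4-oxo-4H-chromen-2-yl]phenyl; FlH = 2-(benzyloxy)-5-(5-hydroxy-7-methoxy-4-oxo-4H-chromen-2-yl)phenyl; TIPS = triisopropylsilyl.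

**Route**

Step 1
Reactants: 1 2',6'-dihydroxy-4'-methoxyacetophenone
Product: 2 2'-(benzyloxy)-6'-hydroxy-4'-methoxyacetophenone
Conditions: BnBr (1.05 equiv), K2CO3, acetone, reflux
Reagents that add atoms: benzyl bromide, BrCc1ccccc1
Why: Williamson O-benzylation should stop at the mono-ether because the remaining hydroxyl is then locked in a hydrogen bond to the acetyl carbonyl.

Step 2
Reactants: 3 3-allyl-4-hydroxybenzaldehyde
Product: 4 3-allyl-4-(benzyloxy)benzaldehyde
Conditions: BnBr, K2CO3, DMF, rt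
Reagents that add atoms: benzyl bromide, BrCc1ccccc1
Why: Williamson etherification of the only phenol; the aldehyde and the allyl group are inert to K2CO3 in DMF.

Step 3
Reactants: 2 2'-(benzyloxy)-6'-hydroxy-4'-methoxyacetophenone; 4 3-allyl-4-(benzyloxy)benzaldehyde
Product: 5 (E)-3-[3-allyl-4-(benzyloxy)phenyl]-1-[2-(benzyloxy)-6-hydroxy-4-methoxyphenyl]prop-2-en-1-one
Conditions: KOH (aq.), EtOH, rt
Reagents that add atoms: none
Why: Claisen–Schmidt aldol condensation of a methyl ketone with an aldehyde that has no α-hydrogen, dehydration giving the E-enone.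

Step 4
Reactants: 5 2'-hydroxychalcone
Product: 6 2-[3-allyl-4-(benzyloxy)phenyl]-5-(benzyloxy)-7-methoxy-4H-chromen-4-one
Conditions: I2 (10 mol%), DMSO, 120 °C
Reagents that add atoms: none
Why: iodine-catalysed oxidative cyclisation of a 2'-hydroxychalcone in DMSO is the standard flavone synthesis (DMSO re-oxidises HI to I2), and a catalytic iodine charge should spare the isolated allyl group and the benzyl ethers.

Step 5
Reactants: 6 allyl flavone
Product: 8 FlBn–CH2–CHO (arylacetaldehyde), via vicinal diol 7 (not isolated)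
Conditions: OsO4 (2 mol%), NaIO4, 2,6-lutidine, dioxane/H2O 3:1, rt
Reagents that add atoms: OsO4, O=[Os](=O)(=O)=O (oxygen carrier); NaIO4, [Na+].[O-][I](=O)(=O)=O (terminal oxygen source)
Why: Lemieux–Johnson oxidation, in which OsO4 dihydroxylates the isolated monosubstituted alkene far faster than the electron-poor, conjugated C2=C3 bond of the chromone and periodate cleaves the diol.

Step 6
Reactants: 8 FlBn–CH2–CHO
Product: 9 FlBn–CH2–CO2H (arylacetic acid)
Conditions: NaClO2, NaH2PO4, 2-methyl-2-butene, t-BuOH/THF/H2O, 0 °C → rt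
Reagents that add atoms: sodium chlorite, [Na+].[O-]Cl=O
Why: Pinnick oxidation converts the aldehyde to the acid under buffered conditions that leave benzyl ethers and the chromone untouched, 2-methyl-2-butene trapping HOCl.

Step 7
Reactants: 9 FlBn–CH2–CO2H; 10 (S)-4-benzyl-1,3-oxazolidin-2-one
Product: 12 (S)-4-benzyl-3-(FlBn-acetyl)-1,3-oxazolidin-2-one, via mixed pivalic anhydride 11 (not isolated)
Conditions: t-BuCOCl, Et3N, THF, −20 °C; then 10, LiCl, −20 °C → rt
Reagents that add atoms: none
Why: N-acylation of the oxazolidinone through the mixed pivalic anhydride with Et3N and LiCl needs no strong base, so the chromone is never exposed to a lithiated nucleophile.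

Step 8
Reactants: 13 4-hydroxybenzyl alcohol
Product: 15 [4-(triisopropylsilyloxy)phenyl]methanol, via sodium phenoxide 14 (not isolated)
Conditions: NaH (1.0 equiv), THF, 0 °C; then i-Pr3SiCl, 0 °C → rt
Reagents that add atoms: chlorotriisopropylsilane, CC(C)[Si](Cl)(C(C)C)C(C)C
Why: one equivalent of NaH deprotonates only the phenol, which is about five pKa units more acidic than the benzylic alcohol, and the phenoxide is then O-silylated selectively.

Step 9
Reactants: 15 [4-(triisopropylsilyloxy)phenyl]methanol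
Product: 16 4-(triisopropylsilyloxy)benzyl bromide
Conditions: CBr4, PPh3, CH2Cl2, 0 °C
Reagents that add atoms: carbon tetrabromide, BrC(Br)(Br)Br
Why: Appel bromination converts the primary benzylic alcohol to the bromide under neutral conditions that keep the aryl silyl ether.

Step 10
Reactants: 12 (S)-4-benzyl-3-(FlBn-acetyl)-1,3-oxazolidin-2-one; 16 4-(triisopropylsilyloxy)benzyl bromide
Product: 18 (S)-4-benzyl-3-{(2S)-2-FlBn-3-[4-(TIPS-oxy)phenyl]propanoyl}-1,3-oxazolidin-2-one, via sodium Z-enolate 17 (not isolated)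
Conditions: NaN(SiMe3)2, THF, −78 °C; then 16, −78 → −40 °C
Reagents that add atoms: none
Why: Evans asymmetric alkylation, in which the benzylic bromide attacks the chelated sodium Z-enolate on the face opposite the C4 benzyl group of the (S)-auxiliary and so sets the future C3 centre as S (the same spatial arrangement is 3R in the flavanone).

Step 11
Reactants: 18 alkylated imide
Product: 20 (2S)-2-FlBn-3-[4-(TIPS-oxy)phenyl]propanoic acid, via peroxy acid 19 (not isolated)
Conditions: LiOH, H2O2 (30% aq.), THF/H2O 3:1, 0 °C; then aq. Na2SO3; aq. HCl to pH 3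
Reagents that add atoms: hydrogen peroxide, OO
Why: lithium hydroperoxide attacks the exocyclic imide carbonyl selectively (standard cleavage of the Evans auxiliary, which is recovered as 10) and is too weakly basic to epimerise the α-aryl centre or to epoxidise the flavone, sulfite then reducing the peroxy acid.

Step 12
Reactants: 20 (2S)-2-FlBn-3-[4-(TIPS-oxy)phenyl]propanoic acid
Product: 21 (2S)-2-FlBn-3-[4-(TIPS-oxy)phenyl]propan-1-ol
Conditions: BH3·SMe2, THF, 0 °C → rt; MeOH quench
Reagents that add atoms: none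
Why: chemoselective borane reduction, since borane reduces a carboxylic acid much faster than the vinylogous-ester carbonyl of the chromone and no base touches the stereocentre.

Step 13
Reactants: 21 (2S)-2-FlBn-3-[4-(TIPS-oxy)phenyl]propan-1-ol
Product: 22 (2S)-2-FlBn-3-[4-(TIPS-oxy)phenyl]propanal
Conditions: Dess–Martin periodinane, CH2Cl2, 0 °C → rt; used crude at once
Reagents that add atoms: none
Why: Dess–Martin oxidation gives the α-aryl aldehyde under neutral, non-enolising conditions, and immediate use without chromatography should preserve the stereocentre.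

Step 14
Reactants: 23 1,3,5-tris(benzyloxy)benzene
Product: 24 2-bromo-1,3,5-tris(benzyloxy)benzene
Conditions: NBS (1.0 equiv), CH2Cl2, −78 → 0 °C
Reagents that add atoms: N-bromosuccinimide, O=C1CCC(=O)N1Br
Why: electrophilic aromatic bromination of the symmetric, strongly activated arene with one equivalent of NBS at low temperature can give only one monobromide.

Step 15
Reactants: 24 2-bromo-1,3,5-tris(benzyloxy)benzene; 22 (2S)-2-FlBn-3-[4-(TIPS-oxy)phenyl]propanal
Product: 26 (2S)-2-FlBn-3-[4-(TIPS-oxy)phenyl]-1-[2,4,6-tris(benzyloxy)phenyl]propan-1-ol (both carbinol epimers), via aryllithium 25 (not isolated)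
Conditions: 24, n-BuLi, THF, −78 °C; then 22, −78 °C; AcOH quench
Reagents that add atoms: none
Why: bromine–lithium exchange followed by 1,2-addition of the aryllithium to the aldehyde at −78 °C, which should be much faster than attack on the chromone carbonyl (a vinylogous ester), the two carbinol epimers converging in the next step.

Step 16
Reactants: 26 carbinol (epimer mixture)
Product: 27 (2S)-2-FlBn-3-[4-(TIPS-oxy)phenyl]-1-[2,4,6-tris(benzyloxy)phenyl]propan-1-one
Conditions: Dess–Martin periodinane, CH2Cl2, rt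
Reagents that add atoms: none
Why: Dess–Martin oxidation of the benzylic carbinol to the aryl ketone needs no base, and the doubly ortho-substituted aryl ketone is twisted and enolises slowly.

Step 17
Reactants: 27 tris(benzyloxy)phenyl ketone
Product: 28 (2S)-1-[2,4-bis(benzyloxy)-6-hydroxyphenyl]-2-FlH-3-[4-(TIPS-oxy)phenyl]propan-1-one
Conditions: MgBr2·OEt2, toluene/Et2O, 70 °C; aq. HCl work-up
Reagents that add atoms: none
Why: chelation-controlled ether cleavage, in which MgBr2 bridges a carbonyl oxygen and a flanking benzyloxy oxygen and bromide removes the benzyl group, so only the flavone 5-O-benzyl group and one ortho benzyl ether of ring A should fall; after the first ring A cleavage the magnesium phenoxide holds the ketone and the second ortho ether is no longer activated.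

Step 18
Reactants: 28 silyl-protected diphenol
Product: 29 (2S)-1-[2,4-bis(benzyloxy)-6-hydroxyphenyl]-2-FlH-3-(4-hydroxyphenyl)propan-1-one
Conditions: n-Bu4NF, AcOH (1:1), THF, 0 °C
Reagents that add atoms: none
Why: fluoride-mediated desilylation of the aryl silyl ether, with acetic acid buffering so that the medium cannot enolise the α-aryl ketone.

Step 19
Reactants: 29 (2S)-1-[2,4-bis(benzyloxy)-6-hydroxyphenyl]-2-FlH-3-(4-hydroxyphenyl)propan-1-one
Product: 31 (2S,3R)-5,7-bis(benzyloxy)-3-FlH-2-(4-hydroxyphenyl)chroman-4-one, via para-quinone methide 30 (not isolated)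
Conditions: graphite anode, Pt cathode, undivided cell, constant current (about 2 F/mol), n-Bu4NPF6 (0.1 M), HFIP/CH2Cl2 4:1, 0 °C
Reagents that add atoms: none
Why: Proposed new method: proton-coupled two-electron oxidation of the ring B phenol, the only phenol of 29 not locked in a hydrogen bond to a carbonyl group, should give through the phenoxonium ion the para-quinone methide 30, whose exocyclic carbon (the future C2) is attacked by the ring A hydroxyl in a 1,6-addition that restores the aromaticity of ring B and forms O1–C2. The closest known reaction type is the oxidation of 4-alkylphenols (DDQ, Ag2O or an anode) to para-quinone methides with intramolecular capture by a phenol, as in the closure of 1-(2-hydroxyaryl)-3-(4-hydroxyaryl)propanes to flavans; here it is extended to a ketone with an enolisable stereocentre next to the methide. Ring C closes in the 6-exo-trig mode. C2 is controlled by the existing C3 centre: in the chair-like transition state the C3 aryl group and the quinone methide ring both sit pseudo-equatorial, which gives the 2,3-trans (2S,3R) isomer, and because phenol addition to the methide is reversible in HFIP any cis isomer can return through 30 without touching C3. The step needs chemoselective oxidation of ring B (the two other free hydroxyls are chelated to and conjugated with carbonyl groups, the aryl benzyl ethers oxidise at higher potential, and the charge is limited to about two faradays per mole) and a cyclisation faster than the prototropic shift of the C3 hydrogen that would give the achiral α-aryl chalcone; the base-free, weakly acidic fluorinated alcohol, the low temperature and the intramolecular six-membered closure are meant to secure this.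

Step 20
Reactants: 31 tri-O-benzyl flavanone–flavone
Product: 32 (2S,3R)-5,7-dihydroxy-3-[2-hydroxy-5-(5-hydroxy-7-methoxy-4-oxo-4H-chromen-2-yl)phenyl]-2-(4-hydroxyphenyl)chroman-4-one (target)
Conditions: H2 (1 atm), Pd/C (10% palladium on carbon), THF/MeOH, rt
Reagents that add atoms: none
Why: hydrogenolysis of the three benzyl ethers over Pd/C under one atmosphere of hydrogen at room temperature, stopped after uptake of three equivalents so that the chromone C2=C3 bond and the benzylic C2–O1 bond of the flavanone stay intact.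

**Compound list**

1 | 2',6'-dihydroxy-4'-methoxyacetophenone | CC(=O)c1c(O)cc(OC)cc1O | starting material
2 | 2'-(benzyloxy)-6'-hydroxy-4'-methoxyacetophenone | CC(=O)c1c(O)cc(OC)cc1OCc1ccccc1 | intermediate
3 | 3-allyl-4-hydroxybenzaldehyde | C=CCc1cc(C=O)ccc1O | starting material
4 | 3-allyl-4-(benzyloxy)benzaldehyde | C=CCc1cc(C=O)ccc1OCc1ccccc1 | intermediate
5 | (E)-3-[3-allyl-4-(benzyloxy)phenyl]-1-[2-(benzyloxy)-6-hydroxy-4-methoxyphenyl]prop-2-en-1-one | COc1cc(O)c(C(=O)/C=C/c2ccc(OCc3ccccc3)c(CC=C)c2)c(OCc2ccccc2)c1 | intermediate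
6 | 2-[3-allyl-4-(benzyloxy)phenyl]-5-(benzyloxy)-7-methoxy-4H-chromen-4-one | COc1cc(OCc2ccccc2)c2c(=O)cc(-c3ccc(OCc4ccccc4)c(CC=C)c3)oc2c1 | intermediate
7 | 2-[4-(benzyloxy)-3-(2,3-dihydroxypropyl)phenyl]-5-(benzyloxy)-7-methoxy-4H-chromen-4-one (racemic diol) | COc1cc(OCc2ccccc2)c2c(=O)cc(-c3ccc(OCc4ccccc4)c(CC(O)CO)c3)oc2c1 | intermediate (not isolated)
8 | 2-FlBn-acetaldehyde | COc1cc(OCc2ccccc2)c2c(=O)cc(-c3ccc(OCc4ccccc4)c(CC=O)c3)oc2c1 | intermediate
9 | 2-FlBn-acetic acid | COc1cc(OCc2ccccc2)c2c(=O)cc(-c3ccc(OCc4ccccc4)c(CC(=O)O)c3)oc2c1 | intermediate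
10 | (S)-4-benzyl-1,3-oxazolidin-2-one | O=C1N[C@@H](Cc2ccccc2)CO1 | starting material
11 | mixed anhydride of 9 with pivalic acid | COc1cc(OCc2ccccc2)c2c(=O)cc(-c3ccc(OCc4ccccc4)c(CC(=O)OC(=O)C(C)(C)C)c3)oc2c1 | intermediate (not isolated)
12 | (S)-4-benzyl-3-(FlBn-acetyl)-1,3-oxazolidin-2-one | COc1cc(OCc2ccccc2)c2c(=O)cc(-c3ccc(OCc4ccccc4)c(CC(=O)N4C(=O)OC[C@@H]4Cc4ccccc4)c3)oc2c1 | intermediate
13 | 4-hydroxybenzyl alcohol | OCc1ccc(O)cc1 | starting material
14 | sodium 4-(hydroxymethyl)phenoxide | OCc1ccc([O-])cc1.[Na+] | intermediate (not isolated)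
15 | [4-(triisopropylsilyloxy)phenyl]methanol | OCc1ccc(O[Si](C(C)C)(C(C)C)C(C)C)cc1 | intermediate
16 | 4-(triisopropylsilyloxy)benzyl bromide | BrCc1ccc(O[Si](C(C)C)(C(C)C)C(C)C)cc1 | intermediate
17 | sodium (Z)-enolate of 12 | COc1cc(OCc2ccccc2)c2c(=O)cc(-c3ccc(OCc4ccccc4)c(/C=C(\[O-])N4C(=O)OC[C@@H]4Cc4ccccc4)c3)oc2c1.[Na+] | intermediate (not isolated)
18 | (S)-4-benzyl-3-{(2S)-2-FlBn-3-[4-(TIPS-oxy)phenyl]propanoyl}-1,3-oxazolidin-2-one | COc1cc(OCc2ccccc2)c2c(=O)cc(-c3ccc(OCc4ccccc4)c([C@H](Cc4ccc(O[Si](C(C)C)(C(C)C)C(C)C)cc4)C(=O)N4C(=O)OC[C@@H]4Cc4ccccc4)c3)oc2c1 | intermediate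
19 | (2S)-2-FlBn-3-[4-(TIPS-oxy)phenyl]propaneperoxoic acid | COc1cc(OCc2ccccc2)c2c(=O)cc(-c3ccc(OCc4ccccc4)c([C@H](Cc4ccc(O[Si](C(C)C)(C(C)C)C(C)C)cc4)C(=O)OO)c3)oc2c1 | intermediate (not isolated)
20 | (2S)-2-FlBn-3-[4-(TIPS-oxy)phenyl]propanoic acid | COc1cc(OCc2ccccc2)c2c(=O)cc(-c3ccc(OCc4ccccc4)c([C@H](Cc4ccc(O[Si](C(C)C)(C(C)C)C(C)C)cc4)C(=O)O)c3)oc2c1 | intermediate
21 | (2S)-2-FlBn-3-[4-(TIPS-oxy)phenyl]propan-1-ol | COc1cc(OCc2ccccc2)c2c(=O)cc(-c3ccc(OCc4ccccc4)c([C@H](Cc4ccc(O[Si](C(C)C)(C(C)C)C(C)C)cc4)CO)c3)oc2c1 | intermediate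
22 | (2S)-2-FlBn-3-[4-(TIPS-oxy)phenyl]propanal | COc1cc(OCc2ccccc2)c2c(=O)cc(-c3ccc(OCc4ccccc4)c([C@H](Cc4ccc(O[Si](C(C)C)(C(C)C)C(C)C)cc4)C=O)c3)oc2c1 | intermediate
23 | 1,3,5-tris(benzyloxy)benzene | c1c(OCc2ccccc2)cc(OCc2ccccc2)cc1OCc1ccccc1 | starting material
24 | 2-bromo-1,3,5-tris(benzyloxy)benzene | Brc1c(OCc2ccccc2)cc(OCc2ccccc2)cc1OCc1ccccc1 | intermediate
25 | 2,4,6-tris(benzyloxy)phenyllithium | [Li]c1c(OCc2ccccc2)cc(OCc2ccccc2)cc1OCc1ccccc1 | intermediate (not isolated)
26 | (2S)-2-FlBn-3-[4-(TIPS-oxy)phenyl]-1-[2,4,6-tris(benzyloxy)phenyl]propan-1-ol (both C1 epimers) | COc1cc(OCc2ccccc2)c2c(=O)cc(-c3ccc(OCc4ccccc4)c([C@H](Cc4ccc(O[Si](C(C)C)(C(C)C)C(C)C)cc4)C(O)c4c(OCc5ccccc5)cc(OCc5ccccc5)cc4OCc4ccccc4)c3)oc2c1 | intermediate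
27 | (2S)-2-FlBn-3-[4-(TIPS-oxy)phenyl]-1-[2,4,6-tris(benzyloxy)phenyl]propan-1-one | COc1cc(OCc2ccccc2)c2c(=O)cc(-c3ccc(OCc4ccccc4)c([C@H](Cc4ccc(O[Si](C(C)C)(C(C)C)C(C)C)cc4)C(=O)c4c(OCc5ccccc5)cc(OCc5ccccc5)cc4OCc4ccccc4)c3)oc2c1 | intermediate
28 | (2S)-1-[2,4-bis(benzyloxy)-6-hydroxyphenyl]-2-FlH-3-[4-(TIPS-oxy)phenyl]propan-1-one | COc1cc(O)c2c(=O)cc(-c3ccc(OCc4ccccc4)c([C@H](Cc4ccc(O[Si](C(C)C)(C(C)C)C(C)C)cc4)C(=O)c4c(O)cc(OCc5ccccc5)cc4OCc4ccccc4)c3)oc2c1 | intermediate
29 | (2S)-1-[2,4-bis(benzyloxy)-6-hydroxyphenyl]-2-FlH-3-(4-hydroxyphenyl)propan-1-one | COc1cc(O)c2c(=O)cc(-c3ccc(OCc4ccccc4)c([C@H](Cc4ccc(O)cc4)C(=O)c4c(O)cc(OCc5ccccc5)cc4OCc4ccccc4)c3)oc2c1 | intermediate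
30 | 4-{(2S)-3-[2,4-bis(benzyloxy)-6-hydroxyphenyl]-2-FlH-3-oxopropylidene}cyclohexa-2,5-dien-1-one (para-quinone methide) | COc1cc(O)c2c(=O)cc(-c3ccc(OCc4ccccc4)c([C@H](C=C4C=CC(=O)C=C4)C(=O)c4c(O)cc(OCc5ccccc5)cc4OCc4ccccc4)c3)oc2c1 | intermediate (not isolated)
31 | (2S,3R)-5,7-bis(benzyloxy)-3-FlH-2-(4-hydroxyphenyl)chroman-4-one | COc1cc(O)c2c(=O)cc(-c3ccc(OCc4ccccc4)c([C@H]4C(=O)c5c(OCc6ccccc6)cc(OCc6ccccc6)cc5O[C@@H]4c4ccc(O)cc4)c3)oc2c1 | intermediate
32 | (2S,3R)-5,7-dihydroxy-3-[2-hydroxy-5-(5-hydroxy-7-methoxy-4-oxo-4H-chromen-2-yl)phenyl]-2-(4-hydroxyphenyl)chroman-4-one | COc1cc(O)c2c(=O)cc(-c3ccc(O)c([C@H]4C(=O)c5c(O)cc(O)cc5O[C@@H]4c4ccc(O)cc4)c3)oc2c1 | target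

**Step count and risks**

Total: 20 steps. Longest linear sequence: 16 steps (step 1 or 2, then 3–7, 10–13 and 15–20).

Step 19 (anodic ring closure). The quinone methide may lose the C3 hydrogen faster than it cyclises, which would erase the stereocentre. The anode may also over-oxidise the product phenol or attack the benzyloxy arenes. The fallback uses known steps and sets out from 29. Compound 29 is dehydrogenated on purpose with DDQ in dioxane to the (E)-α-aryl-2'-hydroxychalcone F1, the known phenol-assisted dehydrogenation of 4-hydroxydihydrochalcones. F1 is cyclised by oxa-Michael addition (NaOAc, EtOH, reflux) under thermodynamic control to the racemic 2,3-trans flavanone, that is 31 together with its (2R,3S) enantiomer F2. The enantiomers are separated by preparative HPLC on a chiral stationary phase, and the route is rejoined at 31. The cost is that the auxiliary-derived C3 information is no longer used.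

Step 15 (aryllithium addition). The basic, hindered aryllithium may enolise the α-aryl aldehyde, eroding configuration and conversion, or add to the chromone carbonyl. The fallback makes the aryl–carbonyl bond with the arene as a neutral nucleophile and sets out from acid 20 and arene 23. Acid 20 is activated with trifluoroacetic anhydride in CH2Cl2 at 0 °C as the mixed trifluoroacetic anhydride F3. F3 acylates 1,3,5-tris(benzyloxy)benzene 23 in a Friedel–Crafts acylation that needs no Lewis acid for a phloroglucinol ether. This gives ketone 27 directly, where the route is rejoined, and makes steps 12 to 16 unnecessary. The integrity of C3 under these acidic conditions would have to be confirmed on 27.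

Step 17 (chelation-controlled debenzylation). Cleavage at the twisted, doubly ortho-substituted ketone may be sluggish, and the forcing then needed could remove further benzyl groups or epimerise C3 through Lewis acid-promoted enolisation. The fallback builds the differentiation into the ring A nucleophile and sets out from aldehyde 22. Purchasable 3,5-bis(benzyloxy)phenol is converted with MOMCl/i-Pr2NEt to 1,3-bis(benzyloxy)-5-(methoxymethoxy)benzene F4. Ortho-lithiation (n-BuLi, THF, 0 °C), expected mainly between the OMOM and a benzyloxy group, gives 2,4-bis(benzyloxy)-6-(methoxymethoxy)phenyllithium F5. F5 is added to 22 to give carbinol F6, and Dess–Martin oxidation gives ketone F7. MgBr2·OEt2 at room temperature then removes the carbonyl-chelated acetal and the flavone 5-O-benzyl group, both far more labile than a benzyl ether on a twisted ketone, and the route is rejoined at 28.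

**Further compounds**

F1 | step 19 | (E)-1-[2,4-bis(benzyloxy)-6-hydroxyphenyl]-2-FlH-3-(4-hydroxyphenyl)prop-2-en-1-one | COc1cc(O)c2c(=O)cc(-c3ccc(OCc4ccccc4)c(/C(=C\c4ccc(O)cc4)C(=O)c4c(O)cc(OCc5ccccc5)cc4OCc4ccccc4)c3)oc2c1
F2 | step 19 | (2R,3S)-5,7-bis(benzyloxy)-3-FlH-2-(4-hydroxyphenyl)chroman-4-one (enantiomer of 31) | COc1cc(O)c2c(=O)cc(-c3ccc(OCc4ccccc4)c([C@@H]4C(=O)c5c(OCc6ccccc6)cc(OCc6ccccc6)cc5O[C@H]4c4ccc(O)cc4)c3)oc2c1
F3 | step 15 | mixed anhydride of 20 with trifluoroacetic acid | COc1cc(OCc2ccccc2)c2c(=O)cc(-c3ccc(OCc4ccccc4)c([C@H](Cc4ccc(O[Si](C(C)C)(C(C)C)C(C)C)cc4)C(=O)OC(=O)C(F)(F)F)c3)oc2c1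
F4 | step 17 | 1,3-bis(benzyloxy)-5-(methoxymethoxy)benzene | COCOc1cc(OCc2ccccc2)cc(OCc2ccccc2)c1
F5 | step 17 | 2,4-bis(benzyloxy)-6-(methoxymethoxy)phenyllithium | [Li]c1c(OCOC)cc(OCc2ccccc2)cc1OCc1ccccc1
F6 | step 17 | (2S)-1-[2,4-bis(benzyloxy)-6-(methoxymethoxy)phenyl]-2-FlBn-3-[4-(TIPS-oxy)phenyl]propan-1-ol (both C1 epimers) | COc1cc(OCc2ccccc2)c2c(=O)cc(-c3ccc(OCc4ccccc4)c([C@H](Cc4ccc(O[Si](C(C)C)(C(C)C)C(C)C)cc4)C(O)c4c(OCOC)cc(OCc5ccccc5)cc4OCc4ccccc4)c3)oc2c1
F7 | step 17 | (2S)-1-[2,4-bis(benzyloxy)-6-(methoxymethoxy)phenyl]-2-FlBn-3-[4-(TIPS-oxy)phenyl]propan-1-one | COc1cc(OCc2ccccc2)c2c(=O)cc(-c3ccc(OCc4ccccc4)c([C@H](Cc4ccc(O[Si](C(C)C)(C(C)C)C(C)C)cc4)C(=O)c4c(OCOC)cc(OCc5ccccc5)cc4OCc4ccccc4)c3)oc2c1
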